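## Analysis of the target

Target **28** is 8α-acetoxy-14,15,16-trinorlabdane-13,18-dioic acid, a trans-decalin (ring A: C1–C5, C10; ring B: C5–C10) with a propanoic acid chain (C11–C13) on C9. Labdane locants are used for all ring compounds below; β is the face of the C10 methyl (C20) and α the face of H5. The five stereocentres C4, C5, C10, C9 and C8 are contiguous, and C4, C8 and C10 are fully substituted. The three methyls C19, C20 and C17 are all axial on the β face, while the C18 carboxyl, O8 and the C9 chain are equatorial, so O8 is trans to the chain. The tertiary acetate is the sensitive group: acid ionises it, base and hydride remove it, a neighbouring primary hydroxyl can take it over, and it is hard to install late because a free 8-hydroxy-13-ester can close to a δ-lactone. The synthesis is hard because ring B carries four contiguous centres flanked by two quaternary carbons, and because a methyl nucleophile adding to an 8-ketone would approach away from the axial C20 and give the wrong C8 epimer. The strategy rests on the sequence C8(OAc)(Me)–C9–C10–C5 around ring B. O8 and the carbonyl-level carbon C11 sit on adjacent carbons, which is the "ortho" pattern of a 1-oxygenated diene (C8=C7–C6=C5) and a carbonyl-activated dienophile (C9=C10). Ring A then serves as the tether, with C4 as an achiral gem-diester.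

## Retrosynthetic reasoning

**28 ⇒ 27 ⇒ 26.** The O-benzyl bonds and the O8–acetyl bond are cut last. The acetate is built into the diene, but it cannot survive the hydride needed later at C19, so it is put back on the tertiary alcohol **26**. Both acids are benzyl esters at that stage so that the final unmasking of **27** is neutral.

**26 ⇒ 25 ⇒ 24 ⇒ 23 ⇒ 22 ⇒ 21.** The C19 methyl is traced to an ester. Radical deoxygenation links **26** to thionocarbonate **25** and diol **24**. The C19 alcohol of **23** comes from the axial ester of half ester **22**, and **22** comes from triester **21** by a hydrolysis that tells the two C4 esters apart by their surroundings. The cut is made here because a gem-diester keeps the acyclic precursor free of a C4 stereocentre and favours ring closure. The price is this differentiation sequence.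

**21 ⇒ 20 ⇒ 18 + 19.** The C11–C12 bond is cut at the alkene of **20**. C11 is the activating carbonyl of the dienophile, so it arrives as an acyl carbon, and a two-carbon olefination of aldehyde **18** with ylide **19** completes the chain.

**18 ⇒ 17 ⇒ 16 ⇒ 15.** These are functional-group changes only. The auxiliary leaves **16** as thioester **17**, which is reduced directly to the aldehyde. A C11 alcohol next to the acetate is thereby avoided. The ring alkene of **15** is saturated first, while the acetate is still the only allylic function.

**15 ⇒ 14.** This is the key disconnection: C8–C9 and C5–C10 are cut, which opens rings B and A at once. It is chosen over any cut in ring A because it removes four stereocentres and both rings in one step and reduces the stereochemistry to two alkene geometries and one auxiliary. The forward reaction must join C5 to the quaternary C10 and the fully substituted C8 to C9, on one face of the dienophile, through the endo, trans-fused transition state. The (S)-auxiliary **5** is the antipode that the chelate model requires.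

**14 ⇒ 13 ⇒ 11 + 12.** The enol O–acetyl bond is cut to give enone **13**. Enolisation toward C5 moves the unsaturation into conjugation with C4, which solves the problem of attaching a dienyl group to a quaternary malonate carbon. The C6=C7 bond of **13** is cut by cross-metathesis into the allyl group of **11** and enone **12**.

**11 ⇒ 8 + 9.** The C3–C4 bond is cut by malonate alkylation. Allylmalonate **9** is alkylated with iodide **8** so that C4 is quaternary once the imide arm is on, and no enolate is left to attack the enoyl imide.

**8 ⇒ 7 ⇒ 4 + 5; 4 ⇒ 1.** The N–C11 bond is cut to acid **4** and auxiliary **5**. The (E)-trisubstituted alkene of **4** is cut at C10–C20 and C9–C11 by syn carbometalation of alkyne **1** and carboxylation. This route is preferred over a ketone olefination because it fixes the geometry that later sets C9 relative to C10.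

## Alternatives that were turned down

**Alternative 1:** Ring B is taken from quinone **A1** and ring A is made by an intermolecular Diels–Alder reaction with dienyl silyl ether **A2** under a chiral cationic boron Lewis acid. The reaction forms C1–C10 and C4–C5 and gives the cis-fused endo adduct **A3**.
- For: it is convergent, both partners are one or two steps from commercial material, no auxiliary is needed, and catalytic asymmetric quinone cycloadditions are far better precedented than the chosen key step. Both quaternary carbons of ring A are set at once.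
- Against: ring B arrives as an enedione. C5 must be epimerised and the C6 oxygen deleted. The C9 carbonyl, next to quaternary C10, must be turned into a CH bearing a three-carbon chain. The C8 oxygen must be added to the enone from the correct face. None of C8 and C9 is set by the key step, and the diene terminus of **A2** is 1,1-disubstituted, so it has the same inside-substituent handicap as **14**.
- Comparison: **A3** wins on precedent and convergence. The chosen route offers ring B with only the oxygen that the target keeps and with C8, C9, C10 and C5 already correct.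

**Alternative 2:** The C9–C10 bond is cut. Keto ester **A4**, a ring-A cyclohexane with an exocyclic methylene at C10, closes ring B by a thermal Conia-ene reaction to the 8-keto-9-carboxylate **A5**.
- For: the C10 methyl is created from a methylene without a reagent. C4 enters with its real methyl and carboxyl, so no ester differentiation or deoxygenation is needed. On this point it is clearly stronger than the chosen route.
- Against: an enol–ene reaction onto an unactivated 1,1-disubstituted alkene needs very high temperature or special metal catalysis. **A4** needs its own enantioselective synthesis of the vicinal C4/C5 pair. Only C9 and C10 are set. The 8-ketone of **A5** is part of an enolisable β-keto ester, and a methyl nucleophile would add from the α face, away from the axial C20, giving the C8 epimer of the target.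
- Comparison: the chosen route derives the C8 methyl and oxygen from the geometry of an enol acetate, which is independent of the facial bias of the decalin. It pays for this with the C4 sequence.

**Alternative 3:** C3–C4 and C5–C10 are cut. Lactone triene **A6**, made from an epoxide, already holds C8 and C9 in a δ-lactone and cyclises on heating to the tricyclic lactone **A7**.
- For: the lactone protects O8 and C13 together. The dienophile geometry sets C4 with methyl and ester directly. The end game is only hydrogenation, lactone opening and acetylation, so after the key step it is much shorter than the chosen route.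
- Against: facial control rests on two stereocentres on a flexible tether. The tether forces the nucleophilic diene terminus C3 onto the α-carbon C4 of the enoate, an electronic mismatch that only heat can overcome. The diene terminus C10 is 1,1-disubstituted with its methyl inside, and the dienophile is trisubstituted. **A6** also needs a multistep asymmetric synthesis of a tertiary carbinol next to a diene-bearing centre.
- Comparison: **A7** is stronger on step economy. The chosen route offers Lewis-acid activation with absolute control from a recoverable auxiliary, an electronically matched first bond (C5, para to the acetoxy donor, onto the β-carbon C10), and a precursor reached in six steps from simple building blocks.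

Key step: step 7

## Route

Remark on the chemistry: dimethyl allylmalonate **9** and ylide **19** are taken as commercial, which saves a first malonate allylation.

Step 1
Reactants: 1 5-chloropent-1-yne
Product: 4 (E)-6-chloro-3-methylhex-2-enoic acid, via alkenylalane 2 (not isolated), via lithium alanate 3 (not isolated)
Conditions: Me3Al, Cp2ZrCl2 (cat.), CH2Cl2, rt; evaporate; n-BuLi, THF/hexane, −78 °C; CO2; aq. HCl
Reagents that add atoms: trimethylaluminium, C[Al](C)C; carbon dioxide, O=C=O
Why: Negishi zirconium-catalysed carboalumination adds methyl and aluminium syn across the alkyne with the metal on the terminal carbon, and the derived alanate is carboxylated with retention, so C11 ends up cis to the C20 methyl; the primary chloride is inert to both organometallics at low temperature.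

Step 2
Reactants: 4 (E)-6-chloro-3-methylhex-2-enoic acid; 5 (S)-4-benzyloxazolidin-2-one
Product: 7 (S)-4-benzyl-3-[(E)-6-chloro-3-methylhex-2-enoyl]oxazolidin-2-one, via mixed pivalic anhydride 6 (not isolated)
Conditions: PivCl, Et3N, THF, −20 °C; then 5, LiCl, rt
Reagents that add atoms: none
Why: N-acylation through the mixed anhydride with LiCl/Et3N activation; the oxazolidinone attacks the unhindered enoyl carbonyl, and the mild amine conditions avoid deconjugation of the β-methyl enoyl unit.

Step 3
Reactants: 7 (S)-4-benzyl-3-[(E)-6-chloro-3-methylhex-2-enoyl]oxazolidin-2-one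
Product: 8 (S)-4-benzyl-3-[(E)-6-iodo-3-methylhex-2-enoyl]oxazolidin-2-one
Conditions: NaI, acetone, reflux
Reagents that add atoms: sodium iodide, [Na+].[I-]
Why: Finkelstein exchange, driven by precipitation of NaCl, turns the sluggish chloride into a primary iodide that alkylates at room temperature.

Step 4
Reactants: 9 dimethyl 2-allylmalonate; 8 (S)-4-benzyl-3-[(E)-6-iodo-3-methylhex-2-enoyl]oxazolidin-2-one
Product: 11 dimethyl 2-allyl-2-{(E)-6-[(S)-4-benzyl-2-oxooxazolidin-3-yl]-4-methyl-6-oxohex-4-en-1-yl}malonate, via sodium malonate enolate 10 (not isolated)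
Conditions: NaH, THF/DMF, 0 °C; then 8, rt
Reagents that add atoms: none
Why: SN2 alkylation of the soft malonate anion; the product is quaternary at C4, so no enolate remains that could add to the enoyl imide, and the β,β-disubstitution of that acceptor protects it from the malonate.

Step 5
Reactants: 11 dimethyl 2-allyl-2-{(E)-6-[(S)-4-benzyl-2-oxooxazolidin-3-yl]-4-methyl-6-oxohex-4-en-1-yl}malonate; 12 but-3-en-2-one
Product: 13 dimethyl 2-{(E)-6-[(S)-4-benzyl-2-oxooxazolidin-3-yl]-4-methyl-6-oxohex-4-en-1-yl}-2-[(E)-4-oxopent-2-en-1-yl]malonate
Conditions: 12 (3 equiv), second-generation Hoveyda–Grubbs catalyst RuCl2(H2IMes)(=CH-2-(i-PrO)C6H4) (3 mol%), CH2Cl2, 40 °C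
Reagents that add atoms: none
Why: Olefin cross-metathesis of a terminal alkene with an electron-poor partner is selective for the (E)-enone; the trisubstituted enoyl imide alkene does not take part.

Step 6
Reactants: 13 dimethyl 2-{(E)-6-[(S)-4-benzyl-2-oxooxazolidin-3-yl]-4-methyl-6-oxohex-4-en-1-yl}-2-[(E)-4-oxopent-2-en-1-yl]malonate
Product: 14 dimethyl 2-[(1E,3Z)-4-acetoxypenta-1,3-dien-1-yl]-2-{(E)-6-[(S)-4-benzyl-2-oxooxazolidin-3-yl]-4-methyl-6-oxohex-4-en-1-yl}malonate
Conditions: isopropenyl acetate, TsOH·H2O (5 mol%), 90 °C, acetone distilled off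
Reagents that add atoms: isopropenyl acetate, CC(=C)OC(C)=O
Why: Acid-catalysed enol acetylation by transesterification equilibrates to the linear conjugated dienyl acetate, as with Δ4-3-keto steroids. The (5E,7Z) isomer should dominate because the acetoxy group, not the methyl, is then cis to the vinyl residue and C4 lies trans across C5=C6; any 7E isomer is removed by chromatography.

Step 7
Reactants: 14 dimethyl 2-[(1E,3Z)-4-acetoxypenta-1,3-dien-1-yl]-2-{(E)-6-[(S)-4-benzyl-2-oxooxazolidin-3-yl]-4-methyl-6-oxohex-4-en-1-yl}malonate
Product: 15 dimethyl 8α-acetoxy-9β-[(S)-4-benzyl-2-oxooxazolidine-3-carbonyl]-8β,10β-dimethyl-5αH-Δ6-trans-octalin-4,4-dicarboxylate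
Conditions: Me2AlCl (3 equiv), CH2Cl2, −30 → 0 °C
Reagents that add atoms: none
Why: Proposed new method: bidentate chelation of the imide by the dimethylaluminium cation locks the enoyl unit s-cis and lowers its LUMO, so the dienyl acetate adds in an asynchronous concerted [4+2] in which C5 (para to the acetoxy donor) leads onto the electrophilic β-carbon C10 and C8–C9 follows; the closest known reaction is the Me2AlCl-promoted type 1 intramolecular Diels–Alder of (E,E)-trienimides with the same auxiliary, which has not been shown with a β,β-disubstituted dienophile and a 1-acetoxy-1-methyl diene terminus. Ring B is the cyclohexene formed by the cycloaddition itself (C5–C10 and C8–C9), and ring A closes in the same event because the four-atom malonate tether C1–C4 joins C10 to C5 and adopts a chair in the trans-fused transition state. C10 and C9 are set relative to each other by the (E)-dienophile (C20 cis to C11) and in the absolute sense by the benzyl group of the (S)-auxiliary, which blocks one face of the chelate. C5 follows from the endo arrangement with the imide under the diene and the tether exo, which places H5 anti to the C10 methyl. C8 follows from the (Z)-enol acetate, whose inside acetoxy group ends up trans to C11 and whose outside methyl ends up syn to C20. The step needs facial, endo and geometric fidelity: the first rests on the chelated auxiliary, the second on the endo preference of chelated trienimides reinforced by the tether, the third on suprafacial addition to geometrically pure 14. The gem-diester favours the coiled conformer, and the inside substituent on the diene is the small acetoxy group and not the methyl.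

Step 8
Reactants: 15 dimethyl 8α-acetoxy-9β-[(S)-4-benzyl-2-oxooxazolidine-3-carbonyl]-8β,10β-dimethyl-5αH-Δ6-trans-octalin-4,4-dicarboxylate
Product: 16 dimethyl 8α-acetoxy-9β-[(S)-4-benzyl-2-oxooxazolidine-3-carbonyl]-8β,10β-dimethyl-5αH-trans-decalin-4,4-dicarboxylate
Conditions: H2 (1 atm), PtO2, EtOAc, rt
Reagents that add atoms: none
Why: Heterogeneous hydrogenation of the cis-disubstituted ring alkene; platinum is used instead of palladium to avoid hydrogenolysis of the tertiary allylic acetate, and no stereocentre is formed.

Step 9
Reactants: 16 dimethyl 8α-acetoxy-9β-[(S)-4-benzyl-2-oxooxazolidine-3-carbonyl]-8β,10β-dimethyl-5αH-trans-decalin-4,4-dicarboxylate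
Product: 17 dimethyl 8α-acetoxy-9β-[(ethylthio)carbonyl]-8β,10β-dimethyl-5αH-trans-decalin-4,4-dicarboxylate
Conditions: EtSH, n-BuLi, THF, 0 °C
Reagents that add atoms: ethanethiol, CCS
Why: Transacylation of the imide by lithium ethanethiolate, a small and weakly basic nucleophile that attacks the exocyclic carbonyl, releases the auxiliary and leaves the methyl esters and the tertiary acetate alone. C9–H is not removed, because enolisation would place an exocyclic double bond between two fully substituted carbons.

Step 10
Reactants: 17 dimethyl 8α-acetoxy-9β-[(ethylthio)carbonyl]-8β,10β-dimethyl-5αH-trans-decalin-4,4-dicarboxylate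
Product: 18 dimethyl 8α-acetoxy-9β-formyl-8β,10β-dimethyl-5αH-trans-decalin-4,4-dicarboxylate
Conditions: Et3SiH, 10% Pd/C, acetone, rt
Reagents that add atoms: none
Why: Fukuyama reduction (acyl–palladium formation and hydride transfer from the silane) gives the aldehyde without passing through a C11 alcohol, which would invite migration of the neighbouring acetate; the esters are untouched.

Step 11
Reactants: 18 dimethyl 8α-acetoxy-9β-formyl-8β,10β-dimethyl-5αH-trans-decalin-4,4-dicarboxylate; 19 methyl (triphenylphosphoranylidene)acetate
Product: 20 dimethyl 8α-acetoxy-9β-[(E)-2-(methoxycarbonyl)vinyl]-8β,10β-dimethyl-5αH-trans-decalin-4,4-dicarboxylate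
Conditions: 19 (3 equiv), toluene, 90 °C
Reagents that add atoms: none
Why: Wittig olefination with a stabilised ylide under neutral conditions gives the (E)-enoate; the equatorial acetoxy group is not antiperiplanar to C9–H, which disfavours β-elimination.

Step 12
Reactants: 20 dimethyl 8α-acetoxy-9β-[(E)-2-(methoxycarbonyl)vinyl]-8β,10β-dimethyl-5αH-trans-decalin-4,4-dicarboxylate
Product: 21 dimethyl 8α-acetoxy-9β-[2-(methoxycarbonyl)ethyl]-8β,10β-dimethyl-5αH-trans-decalin-4,4-dicarboxylate
Conditions: H2 (1 atm), 10% Pd/C, EtOAc, rt
Reagents that add atoms: none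
Why: Catalytic hydrogenation of the conjugated alkene; no stereocentre is created and the tertiary acetate, no longer allylic, is stable.

Step 13
Reactants: 21 dimethyl 8α-acetoxy-9β-[2-(methoxycarbonyl)ethyl]-8β,10β-dimethyl-5αH-trans-decalin-4,4-dicarboxylate
Product: 22 8α-hydroxy-14,15,16-trinorlabdane-13,18,19-trioic acid 19-methyl ester
Conditions: KOH, MeOH/H2O (4:1), 65 °C; then 1 M HCl, 0 °C; used at once
Reagents that add atoms: potassium hydroxide, [K+].[OH-]
Why: Saponification: the side-chain ester, the tertiary acetate and the equatorial (α) C4 ester are hydrolysed, while the axial (β) ester, 1,3-diaxial to the C10 methyl and next to the new carboxylate, should resist. This facial discrimination defines C4 (α-CO2H = C18).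

Step 14
Reactants: 22 8α-hydroxy-14,15,16-trinorlabdane-13,18,19-trioic acid 19-methyl ester
Product: 23 8α,19-dihydroxy-14,15,16-trinorlabdane-13,18-dioic acid
Conditions: LiEt3BH (8 equiv), THF, 0 → 50 °C; then 1 M HCl, 0 °C; used crude
Reagents that add atoms: none
Why: Lithium triethylborohydride reduces hindered esters but leaves lithium carboxylates, so only the axial ester becomes the C19 alcohol.

Step 15
Reactants: 23 8α,19-dihydroxy-14,15,16-trinorlabdane-13,18-dioic acid
Product: 24 dibenzyl 8α,19-dihydroxy-14,15,16-trinorlabdane-13,18-dioate
Conditions: BnBr, Cs2CO3, DMF, rt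
Reagents that add atoms: benzyl bromide, BrCc1ccccc1
Why: O-Alkylation of the caesium carboxylates is insensitive to hindrance at the acyl carbon and leaves both hydroxyl groups free; benzyl esters allow neutral unmasking at the end.

Step 16
Reactants: 24 dibenzyl 8α,19-dihydroxy-14,15,16-trinorlabdane-13,18-dioate
Product: 25 dibenzyl 8α-hydroxy-19-[(phenoxycarbonothioyl)oxy]-14,15,16-trinorlabdane-13,18-dioate
Conditions: PhOC(S)Cl, pyridine, DMAP (cat.), CH2Cl2, 0 °C → rt
Reagents that add atoms: O-phenyl chlorothionoformate, S=C(Cl)Oc1ccccc1
Why: Acylation with the chlorothionoformate takes place only at the primary C19 hydroxyl; the tertiary C8 hydroxyl does not react under these conditions.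

Step 17
Reactants: 25 dibenzyl 8α-hydroxy-19-[(phenoxycarbonothioyl)oxy]-14,15,16-trinorlabdane-13,18-dioate
Product: 26 dibenzyl 8α-hydroxy-14,15,16-trinorlabdane-13,18-dioate
Conditions: Bu3SnH, AIBN, toluene, 100 °C
Reagents that add atoms: none
Why: Barton–McCombie deoxygenation: the stannyl radical adds to the thiocarbonyl sulfur, the C19–O bond fragments and the primary radical takes hydrogen from the stannane, giving the axial C19 methyl without touching C4.

Step 18
Reactants: 26 dibenzyl 8α-hydroxy-14,15,16-trinorlabdane-13,18-dioate
Product: 27 dibenzyl 8α-acetoxy-14,15,16-trinorlabdane-13,18-dioate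
Conditions: Ac2O, Sc(OTf)3 (2 mol%), MeCN, −20 °C
Reagents that add atoms: acetic anhydride, CC(=O)OC(C)=O
Why: Lewis-acid-catalysed acetylation with the anhydride is a known way to acylate hindered tertiary alcohols at low temperature without elimination; the fast intermolecular acetyl transfer should outrun closure of O8 onto the C13 ester.

Step 19
Reactants: 27 dibenzyl 8α-acetoxy-14,15,16-trinorlabdane-13,18-dioate
Product: 28 8α-acetoxy-14,15,16-trinorlabdane-13,18-dioic acid
Conditions: H2 (1 atm), 10% Pd/C, EtOAc, rt
Reagents that add atoms: none
Why: Hydrogenolysis of both benzyl esters under neutral conditions frees the two acids and leaves the tertiary acetate untouched.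

## Compound list

1 | 5-chloropent-1-yne | C#CCCCCl | starting material
2 | (E)-(5-chloro-2-methylpent-1-en-1-yl)dimethylalane | C[Al](C)/C=C(\C)CCCCl | intermediate
3 | lithium butyl[(E)-5-chloro-2-methylpent-1-en-1-yl]dimethylalanate | [Li+].CCCC[Al-](C)(C)/C=C(\C)CCCCl | intermediate
4 | (E)-6-chloro-3-methylhex-2-enoic acid | OC(=O)/C=C(\C)CCCCl | intermediate
5 | (S)-4-benzyloxazolidin-2-one | O=C1N[C@@H](Cc2ccccc2)CO1 | starting material
6 | (E)-6-chloro-3-methylhex-2-enoic pivalic anhydride | CC(C)(C)C(=O)OC(=O)/C=C(\C)CCCCl | intermediate
7 | (S)-4-benzyl-3-[(E)-6-chloro-3-methylhex-2-enoyl]oxazolidin-2-one | O=C(/C=C(\C)CCCCl)N1C(=O)OC[C@@H]1Cc1ccccc1 | intermediate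
8 | (S)-4-benzyl-3-[(E)-6-iodo-3-methylhex-2-enoyl]oxazolidin-2-one | O=C(/C=C(\C)CCCI)N1C(=O)OC[C@@H]1Cc1ccccc1 | intermediate
9 | dimethyl 2-allylmalonate | COC(=O)C(CC=C)C(=O)OC | starting material
10 | sodium enolate of dimethyl 2-allylmalonate | [Na+].COC(=O)[C-](CC=C)C(=O)OC | intermediate
11 | dimethyl 2-allyl-2-{(E)-6-[(S)-4-benzyl-2-oxooxazolidin-3-yl]-4-methyl-6-oxohex-4-en-1-yl}malonate | O=C(/C=C(\C)CCCC(CC=C)(C(=O)OC)C(=O)OC)N1C(=O)OC[C@@H]1Cc1ccccc1 | intermediate
12 | but-3-en-2-one (methyl vinyl ketone) | CC(=O)C=C | starting material
13 | dimethyl 2-{(E)-6-[(S)-4-benzyl-2-oxooxazolidin-3-yl]-4-methyl-6-oxohex-4-en-1-yl}-2-[(E)-4-oxopent-2-en-1-yl]malonate | O=C(/C=C(\C)CCCC(C/C=C/C(C)=O)(C(=O)OC)C(=O)OC)N1C(=O)OC[C@@H]1Cc1ccccc1 | intermediate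
14 | dimethyl 2-[(1E,3Z)-4-acetoxypenta-1,3-dien-1-yl]-2-{(E)-6-[(S)-4-benzyl-2-oxooxazolidin-3-yl]-4-methyl-6-oxohex-4-en-1-yl}malonate | O=C(/C=C(\C)CCCC(C(=O)OC)(C(=O)OC)/C=C/C=C(/C)OC(C)=O)N1C(=O)OC[C@@H]1Cc2ccccc2 | intermediate
15 | dimethyl 8α-acetoxy-9β-[(S)-4-benzyl-2-oxooxazolidine-3-carbonyl]-8β,10β-dimethyl-5αH-Δ6-trans-octalin-4,4-dicarboxylate | CC(=O)O[C@]1(C)C=C[C@@H]2[C@](C)(CCCC2(C(=O)OC)C(=O)OC)[C@H]1C(=O)N3C(=O)OC[C@@H]3Cc4ccccc4 | intermediate
16 | dimethyl 8α-acetoxy-9β-[(S)-4-benzyl-2-oxooxazolidine-3-carbonyl]-8β,10β-dimethyl-5αH-trans-decalin-4,4-dicarboxylate | CC(=O)O[C@]1(C)CC[C@@H]2[C@](C)(CCCC2(C(=O)OC)C(=O)OC)[C@H]1C(=O)N3C(=O)OC[C@@H]3Cc4ccccc4 | intermediate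
17 | dimethyl 8α-acetoxy-9β-[(ethylthio)carbonyl]-8β,10β-dimethyl-5αH-trans-decalin-4,4-dicarboxylate | CC(=O)O[C@]1(C)CC[C@@H]2[C@](C)(CCCC2(C(=O)OC)C(=O)OC)[C@H]1C(=O)SCC | intermediate
18 | dimethyl 8α-acetoxy-9β-formyl-8β,10β-dimethyl-5αH-trans-decalin-4,4-dicarboxylate | CC(=O)O[C@]1(C)CC[C@@H]2[C@](C)(CCCC2(C(=O)OC)C(=O)OC)[C@H]1C=O | intermediate
19 | methyl (triphenylphosphoranylidene)acetate | COC(=O)C=P(c1ccccc1)(c1ccccc1)c1ccccc1 | starting material
20 | dimethyl 8α-acetoxy-9β-[(E)-2-(methoxycarbonyl)vinyl]-8β,10β-dimethyl-5αH-trans-decalin-4,4-dicarboxylate | CC(=O)O[C@]1(C)CC[C@@H]2[C@](C)(CCCC2(C(=O)OC)C(=O)OC)[C@H]1/C=C/C(=O)OC | intermediate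
21 | dimethyl 8α-acetoxy-9β-[2-(methoxycarbonyl)ethyl]-8β,10β-dimethyl-5αH-trans-decalin-4,4-dicarboxylate | CC(=O)O[C@]1(C)CC[C@@H]2[C@](C)(CCCC2(C(=O)OC)C(=O)OC)[C@H]1CCC(=O)OC | intermediate
22 | 8α-hydroxy-14,15,16-trinorlabdane-13,18,19-trioic acid 19-methyl ester (4α-CO2H, 4β-CO2Me) | O[C@]1(C)CC[C@@H]2[C@](C)(CCC[C@@]2(C(=O)OC)C(=O)O)[C@H]1CCC(=O)O | intermediate
23 | 8α,19-dihydroxy-14,15,16-trinorlabdane-13,18-dioic acid | O[C@]1(C)CC[C@@H]2[C@](C)(CCC[C@@]2(CO)C(=O)O)[C@H]1CCC(=O)O | intermediate
24 | dibenzyl 8α,19-dihydroxy-14,15,16-trinorlabdane-13,18-dioate | O[C@]1(C)CC[C@@H]2[C@](C)(CCC[C@@]2(CO)C(=O)OCc3ccccc3)[C@H]1CCC(=O)OCc4ccccc4 | intermediate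
25 | dibenzyl 8α-hydroxy-19-[(phenoxycarbonothioyl)oxy]-14,15,16-trinorlabdane-13,18-dioate | O[C@]1(C)CC[C@@H]2[C@](C)(CCC[C@@]2(COC(=S)Oc5ccccc5)C(=O)OCc3ccccc3)[C@H]1CCC(=O)OCc4ccccc4 | intermediate
26 | dibenzyl 8α-hydroxy-14,15,16-trinorlabdane-13,18-dioate | O[C@]1(C)CC[C@@H]2[C@](C)(CCC[C@@]2(C)C(=O)OCc3ccccc3)[C@H]1CCC(=O)OCc4ccccc4 | intermediate
27 | dibenzyl 8α-acetoxy-14,15,16-trinorlabdane-13,18-dioate | CC(=O)O[C@]1(C)CC[C@@H]2[C@](C)(CCC[C@@]2(C)C(=O)OCc3ccccc3)[C@H]1CCC(=O)OCc4ccccc4 | intermediate
28 | 8α-acetoxy-14,15,16-trinorlabdane-13,18-dioic acid (CNP0196050.1) | CC(=O)O[C@]1(C)CC[C@@H]2[C@](C)(CCC[C@@]2(C)C(=O)O)[C@H]1CCC(=O)O | target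

## Step count and least certain steps

Total: 19 steps. Longest linear sequence: 19 steps (**1** → **28**); compounds **5**, **9**, **12** and **19** are commercial and enter directly.

**Step 7 (key step, proposed new method).** The cycloaddition may fail to occur at temperatures below those at which the Lewis acid ionises the enol acetate of **14** or the tertiary allylic acetate of the adduct. Both new bonds join hindered carbons, and the diene must reach the s-cis form with an acetoxy group inside. Facial control may also erode if the aluminium is held by the two esters instead of the imide. Fallback, from **14** back to **15**: the triene is cyclised without any Lewis acid (toluene, BHT, 150–170 °C, sealed tube). This is the well-known thermal type 1 intramolecular Diels–Alder reaction of malonate-tethered decatrienes. Chelate-controlled induction is given up, and the covalently bound auxiliary serves only as a resolving handle: the diastereomeric cycloadducts are separated by chromatography or crystallisation and **15** is carried on. No compound outside the list is made.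

**Step 6.** The equilibrating enol acetylation may give incomplete geometric control at C7=C8, or some cross-conjugated 2-acetoxy diene from enolisation toward the methyl group, because the selectivity is only thermodynamic. Fallback, from **8** to **14**, bypassing **11** and **13**:
- Deconjugative α-alkylation of dimethyl ethylidenemalonate (LDA, THF/DMPU, −78 °C) with **8** gives dimethyl 2-vinyl-2-{(E)-6-[(S)-4-benzyl-2-oxooxazolidin-3-yl]-4-methyl-6-oxohex-4-en-1-yl}malonate F1.
- 1-Iodopropyne F2 (from 1-(trimethylsilyl)propyne, NIS, AgNO3 cat.) takes up acetic acid by silver-catalysed anti addition (AgBF4 cat., AcOH/Ac2O) to give (Z)-1-iodoprop-1-en-2-yl acetate F3, with iodine cis to the acetoxy group.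
- Heck coupling of F3 with F1 (Pd(OAc)2, Ag2CO3, DMF, 60 °C) forms C6–C7 with retention at C7=C8 and the (E)-geometry at C5=C6, giving **14**.

**Step 9.** The thiolate may attack the ring carbonyl of the auxiliary (ring opening), or the exchange may stall, because the C11 carbonyl lies between two fully substituted carbons. Fallback, from **16** to **17**: hydroperoxide-mediated hydrolysis (LiOH, H2O2, THF/H2O, 0 °C), which is selective for the exocyclic carbonyl of hindered imides, gives 8α-acetoxy-4,4-bis(methoxycarbonyl)-8β,10β-dimethyl-5αH-trans-decalin-9β-carboxylic acid F4 and the auxiliary **5**. Steglich thioesterification of F4 (EtSH, DCC, DMAP cat., CH2Cl2) then gives **17**.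

**Step 13.** Hydroxide may not discriminate well enough between the two C4 esters: over-hydrolysis would lead to a malonic acid and decarboxylation, and too mild conditions would leave the equatorial ester intact. Fallback, from **21** to **22**, with hydride instead of hydroxide as the discriminating reagent:
- LiBH4 (THF/MeOH, rt) reduces the side-chain ester, the acetate and the equatorial ester but not the axial one, giving methyl 8α,13,18-trihydroxy-14,15,16-trinorlabdan-19-oate F5.
- Oxidation (TEMPO cat., PhI(OAc)2; then NaClO2) converts both primary alcohols. The C13 aldehyde closes onto O8, so the product is the δ-lactone acid 8α,13-epoxy-19-methoxy-13,19-dioxo-14,15,16-trinorlabdan-18-oic acid F6.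
- LiOH (THF/H2O, rt) opens the lactone and gives **22** after cold acidification.

**Step 17.** Radical generation at the neopentyl primary C19 may be slow, so the alcohol may be regenerated from the thionocarbonate, or the radical may undergo a 1,2-acyl shift to C4. Fallback, from **24** to **26**, through the classical aldehyde route:
- Dess–Martin periodinane oxidises only the primary alcohol, giving dibenzyl 8α-hydroxy-19-oxo-14,15,16-trinorlabdane-13,18-dioate F7.
- TsNHNH2 (MeOH, rt) gives its tosylhydrazone F8, whose sulfonylated nitrogen does not cyclise onto the neighbouring ester.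
- Reduction with catecholborane, then NaOAc·3H2O (CHCl3, 60 °C), gives **26** with loss of nitrogen.

## Further compounds

F0 | step 7 | none | none
F1 | step 6 | dimethyl 2-vinyl-2-{(E)-6-[(S)-4-benzyl-2-oxooxazolidin-3-yl]-4-methyl-6-oxohex-4-en-1-yl}malonate | O=C(/C=C(\C)CCCC(C=C)(C(=O)OC)C(=O)OC)N1C(=O)OC[C@@H]1Cc1ccccc1
F2 | step 6 | 1-iodopropyne | CC#CI
F3 | step 6 | (Z)-1-iodoprop-1-en-2-yl acetate | I/C=C(/C)OC(C)=O
F4 | step 9 | 8α-acetoxy-4,4-bis(methoxycarbonyl)-8β,10β-dimethyl-5αH-trans-decalin-9β-carboxylic acid | CC(=O)O[C@]1(C)CC[C@@H]2[C@](C)(CCCC2(C(=O)OC)C(=O)OC)[C@H]1C(=O)O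
F5 | step 13 | methyl 8α,13,18-trihydroxy-14,15,16-trinorlabdan-19-oate | O[C@]1(C)CC[C@@H]2[C@](C)(CCC[C@@]2(C(=O)OC)CO)[C@H]1CCCO
F6 | step 13 | 8α,13-epoxy-19-methoxy-13,19-dioxo-14,15,16-trinorlabdan-18-oic acid (δ-lactone acid) | O3[C@]1(C)CC[C@@H]2[C@](C)(CCC[C@@]2(C(=O)OC)C(=O)O)[C@H]1CCC3=O
F7 | step 17 | dibenzyl 8α-hydroxy-19-oxo-14,15,16-trinorlabdane-13,18-dioate | O[C@]1(C)CC[C@@H]2[C@](C)(CCC[C@@]2(C=O)C(=O)OCc3ccccc3)[C@H]1CCC(=O)OCc4ccccc4
F8 | step 17 | tosylhydrazone of dibenzyl 8α-hydroxy-19-oxo-14,15,16-trinorlabdane-13,18-dioate | O[C@]1(C)CC[C@@H]2[C@](C)(CCC[C@@]2(/C=N/NS(=O)(=O)c5ccc(C)cc5)C(=O)OCc3ccccc3)[C@H]1CCC(=O)OCc4ccccc4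
A1 | alternative 1 | 2,6-dimethyl-1,4-benzoquinone | CC1=CC(=O)C=C(C)C1=O
A2 | alternative 1 | (E)-tert-butyldimethyl[(2-methylpenta-2,4-dien-1-yl)oxy]silane | C=C/C=C(\C)CO[Si](C)(C)C(C)(C)C
A3 | alternative 1 | cis-fused endo quinone adduct | O=C1C(C)=CC(=O)[C@H]2[C@]1(C)CC=C[C@@]2(C)CO[Si](C)(C)C(C)(C)C
A4 | alternative 2 | benzyl 2-(5-methoxy-3,5-dioxopentyl)-1-methyl-3-methylenecyclohexane-1-carboxylate (Conia-ene substrate) | COC(=O)CC(=O)CC[C@@H]1C(=C)CCC[C@@]1(C)C(=O)OCc1ccccc1
A5 | alternative 2 | trans-decalin 8-keto-9-carboxylate | O=C1CC[C@@H]2[C@](C)(CCC[C@@]2(C)C(=O)OCc3ccccc3)[C@H]1C(=O)OC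
A6 | alternative 3 | δ-lactone triene (ethyl (E)-enoate on C8 chain, (E)-diene on C9) | O=C1O[C@](C)(CC/C=C(\C)C(=O)OCC)[C@@H](/C(C)=C/C=C)CC1
A7 | alternative 3 | tricyclic lactone ethyl ester with C1=C2 alkene | O=C3O[C@]1(C)CC[C@@H]2[C@](C)(C=CC[C@@]2(C)C(=O)OCC)[C@H]1CC3
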